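**Plan**
- Retrosynthesis: the butenolide is opened at C13=C14 (ring-closing metathesis) and the side chain is cut at C11–C12 (allylation of the C11 aldehyde, albicanal). Ring A is then cut at C1–C2 and C4–C5, which removes a prenyl-type C2–C3–C4 unit from a ring B ketone. Ring B comes from a benzoquinone monoketal.
- Forward: ring B first (C9 by asymmetric conjugate addition, quaternary C10 by two alkylations), then ring A in one [3+3] event, then trans ring fusion, C8 methylene, side chain and butenolide.
- Enabling feature: C1 and C5 both sit on the quaternary C10 of ring B (a 1,3-pair). With boron on C1 and a carbonyl at C5 they match an allyl unit: its α-carbon (C2) accepts C1 by a 1,2-shift, and its gem-dimethyl γ-carbon (C4) adds to C5.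
- Stereochemistry: C9 from the chiral copper catalyst; C10 by relay from C9 (alkylation anti to the C9 arm); C5 by hydrogen-atom-transfer hydrogenation (trans-decalin); C11 by CBS reduction.

Key step: step 7

Remark: carbon numbers C1–C20 are labdane numbers. The (S,R,R) phosphoramidite is assumed to give the 9S sense in step 2; the mirror-image ligand is used if the opposite sense is found.

**Step 1**
Reactants: 1 iodomethyl 2,2-dimethylpropanoate (iodomethyl pivalate); 2 diethylzinc
Product: 3 bis[(pivaloyloxy)methyl]zinc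
Conditions: 1 (2 equiv), Et2Zn (1 equiv), CH2Cl2, −10 °C → rt; EtI and solvent removed in vacuo; taken up in toluene
Reagents that add atoms: iodomethyl 2,2-dimethylpropanoate (second equivalent of 1), CC(C)(C)C(=O)OCI
Why: Iodine–zinc exchange of the α-acyloxyalkyl iodide with Et2Zn, two molecules of 1 per zinc, should give the diorganozinc (a hydroxymethyl anion equivalent that carries C11) together with volatile iodoethane.

**Step 2**
Reactants: 4 4,4-dimethoxycyclohexa-2,5-dien-1-one; 3 bis[(pivaloyloxy)methyl]zinc
Product: 6 [(1S)-2,2-dimethoxy-5-oxocyclohex-3-en-1-yl]methyl pivalate, via zinc enolate 5 (not isolated)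
Conditions: Cu(OTf)2 (2 mol%), (S,R,R)-BINOL-derived N,N-bis(1-phenylethyl)phosphoramidite (4 mol%), toluene, −25 °C; pH 7 buffer
Reagents that add atoms: none
Why: Copper/phosphoramidite-catalysed asymmetric conjugate addition of a diorganozinc should desymmetrize the quinone monoketal, the ligand choosing one of the two enantiotopic enone faces and so setting C9.

**Step 3**
Reactants: 6
Product: 8 [(1S,6R)-2,2-dimethoxy-6-methyl-5-oxocyclohex-3-en-1-yl]methyl pivalate, via lithium enolate 7 (not isolated)
Conditions: LiN(i-Pr)2, THF, −78 °C; MeI, −78 → −20 °C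
Reagents that add atoms: iodomethane, CI
Why: Kinetic enolate alkylation at the only enolizable position (the CH2 that becomes C10) installs the angular methyl carbon; the configuration here does not matter because step 4 re-enolizes.

**Step 4**
Reactants: 8
Product: 10 [(1S,6R)-2,2-dimethoxy-6-methyl-5-oxo-6-[(4,4,5,5-tetramethyl-1,3,2-dioxaborolan-2-yl)methyl]cyclohex-3-en-1-yl]methyl pivalate, via lithium enolate 9 (not isolated)
Conditions: LiN(i-Pr)2, THF/DMPU, −78 °C; ICH2Bpin, −78 → 0 °C
Reagents that add atoms: 2-(iodomethyl)-4,4,5,5-tetramethyl-1,3,2-dioxaborolane, CC1(C)OB(CI)OC1(C)C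
Why: Enolate alkylation with the activated α-boryl iodide builds quaternary C10; the electrophile (C1 with its boron) should enter anti to the adjacent CH2OPiv arm, leaving the methyl cis to that arm as the target needs.

**Step 5**
Reactants: 10
Product: 11 {[(1R,6S)-5,5-dimethoxy-1-methyl-2-oxo-6-[(pivaloyloxy)methyl]cyclohex-3-en-1-yl]methyl}boronic acid
Conditions: NaIO4, NH4OAc, acetone/H2O, rt
Reagents that add atoms: water, O
Why: Oxidative cleavage of the pinacol ester under near-neutral conditions frees the boronic acid, the Lewis acidic form that reacts with diazoalkanes; the ketal, enone and pivalate should survive.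

**Step 6**
Reactants: 12 3-methylbut-2-enal; 13 4-methylbenzenesulfonohydrazide
Product: 14 N'-[(1E)-3-methylbut-2-en-1-ylidene]-4-methylbenzenesulfonohydrazide
Conditions: MeOH, rt
Reagents that add atoms: none
Why: Hydrazone condensation gives the bench-stable precursor of the three-carbon C2–C3–C4 unit; the β,β-dimethyl substitution disfavours aza-Michael cyclization.

**Step 7**
Reactants: 11; 14
Product: 18 [(1S,8aR)-4a-hydroxy-2,2-dimethoxy-5,5,8a-trimethyl-1,2,4a,5,8,8a-hexahydronaphthalen-1-yl]methyl pivalate (either configuration at C4a), via 1-diazo-3-methylbut-2-ene 15 (not isolated), via allylboronic acid 16 (not isolated), via borate ester 17 (not isolated)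
Conditions: K2CO3, 1,4-dioxane, 4 Å MS, 90 °C, slow addition of 14 (2 equiv); aq. NH4Cl
Reagents that add atoms: none
Why: Proposed new method: base converts 14 into the vinyl diazoalkane 15, whose carbon adds to the boron of 11 and triggers a 1,2-shift of the C1 methylene from boron to carbon with loss of N2 (C1–C2 bond), giving the α-substituted γ,γ-dimethylallylboronic acid 16; its gem-dimethyl γ-carbon then adds to the C5 ketone two atoms away (C4–C5 bond) with allyl transposition and transfer of boron to oxygen. The closest known reaction types are the metal-free reductive coupling of tosylhydrazones with boronic acids (which with enal-derived hydrazones passes through such allylboronic acids) and the allylboration of ketones by allylboronic acids; new is their union into a ring-forming [3+3] event. Ring A closes in the second stage as a six-membered ring by intramolecular SE2′ allyl transfer through a boat-like bridged six-centre transition state (B–O, C3–C4 and C1–C10 bridges between C2 and C5), which leaves the C2=C3 alkene cis in the ring. The stereocentre at C2 of 16 is lost on transposition, the new carbinol centre C5 is not controlled and is removed in step 9, and C9 and C10 are not touched. The step needs the boron 1,2-shift to outrun cyclization of 15 to a pyrazole and its cycloaddition to the hindered enone (helped by the Lewis acidic boronic acid and the slow feed of 14), and it needs allyl transfer to C5 to outrun protodeboronation (helped by the 1,3-placement of C1 and C5 on C10 and by dry conditions); α-attack is excluded because it would give a four-membered ring.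

**Step 8**
Reactants: 18
Product: 19 [(1S,8aR)-4a-hydroxy-2,2-dimethoxy-5,5,8a-trimethyldecahydronaphthalen-1-yl]methyl pivalate (either configuration at C4a)
Conditions: H2 (1 atm), Pd/C, EtOAc, trace Et3N, rt
Reagents that add atoms: none
Why: Catalytic hydrogenation should saturate both cis-disubstituted alkenes (C2=C3 and C6=C7), the amine suppressing hydrogenolysis of the allylic C–O bonds.

**Step 9**
Reactants: 19
Product: 20 [(1S,8aR)-2,2-dimethoxy-5,5,8a-trimethyl-1,2,3,5,6,7,8,8a-octahydronaphthalen-1-yl]methyl pivalate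
Conditions: SOCl2, pyridine, CH2Cl2, −10 °C → rt
Reagents that add atoms: none
Why: Dehydration through the chlorosulfite (E2-type) can only go toward C6, the sole neighbour with hydrogen, and avoids a free C5 cation that would invite methyl shifts from C4 or C10.

**Step 10**
Reactants: 20
Product: 21 [(1S,4aS,8aS)-2,2-dimethoxy-5,5,8a-trimethyldecahydronaphthalen-1-yl]methyl pivalate
Conditions: Mn(dpm)3 (10 mol%), PhSiH3, t-BuOOH, i-PrOH, rt
Reagents that add atoms: none
Why: Hydrogen-atom-transfer hydrogenation puts H on C6 and gives the tertiary C5 radical, which should take its hydrogen on the face opposite the axial methyls on C10 and C4 and so set the trans ring fusion (5S).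

**Step 11**
Reactants: 21
Product: 22 [(1S,4aS,8aS)-5,5,8a-trimethyl-2-oxodecahydronaphthalen-1-yl]methyl pivalate
Conditions: PPTS, acetone/H2O, 50 °C
Reagents that add atoms: water, O
Why: Mild acetal hydrolysis unveils the C8 ketone without base, so the β-acyloxy ketone neither eliminates nor epimerizes at C9.

**Step 12**
Reactants: 22
Product: 23 [(1S,4aS,8aS)-5,5,8a-trimethyl-2-methylidenedecahydronaphthalen-1-yl]methyl pivalate
Conditions: Zn, CH2Br2, TiCl4, THF/CH2Cl2, 0 °C → rt
Reagents that add atoms: dibromomethane, BrCBr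
Why: Takai–Lombardo methylenation is non-basic and tolerates esters, so the hindered β-pivaloyloxy ketone should give the C8 exocyclic alkene without E1cB loss of pivalate.

**Step 13**
Reactants: 23
Product: 24 [(1S,4aS,8aS)-5,5,8a-trimethyl-2-methylidenedecahydronaphthalen-1-yl]methanol (albicanol)
Conditions: i-Bu2AlH (2.5 equiv), CH2Cl2, −78 → 0 °C
Reagents that add atoms: none
Why: Hydride reduction cleaves the pivalate and leaves the 1,1-disubstituted alkene untouched.

**Step 14**
Reactants: 24
Product: 25 (1S,4aS,8aS)-5,5,8a-trimethyl-2-methylidenedecahydronaphthalene-1-carbaldehyde (albicanal)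
Conditions: Dess–Martin periodinane, NaHCO3, CH2Cl2, 0 °C; used crude
Reagents that add atoms: none
Why: Buffered Dess–Martin oxidation gives the β,γ-unsaturated aldehyde under neutral conditions that should avoid C9 epimerization and alkene migration into conjugation.

**Step 15**
Reactants: 26 2-(bromomethyl)prop-2-enoic acid; 27 prop-2-en-1-ol
Product: 28 prop-2-en-1-yl 2-(bromomethyl)prop-2-enoate
Conditions: p-TsOH (cat.), excess 27, benzene, reflux, Dean–Stark
Reagents that add atoms: none
Why: Fischer esterification gives the allyl ester that carries C12–C16 and the alkene needed for the later metathesis.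

**Step 16**
Reactants: 25; 28
Product: 30 prop-2-enyl 4-hydroxy-2-methylidene-4-[(1S,4aS,8aS)-5,5,8a-trimethyl-2-methylidenedecahydronaphthalen-1-yl]butanoate (both C4 epimers), via allylic zinc bromide 29 (not isolated)
Conditions: Zn dust, THF/sat. aq. NH4Cl, 0 °C → rt
Reagents that add atoms: none
Why: Barbier allylation with a 2-(alkoxycarbonyl)allyl zinc reagent forms C11–C12 under near-neutral conditions; the C11 configuration is not relied on, since Felkin–Anh addition would favour the wrong epimer and steps 17 and 18 reset it.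

**Step 17**
Reactants: 30
Product: 31 prop-2-enyl 2-methylidene-4-oxo-4-[(1S,4aS,8aS)-5,5,8a-trimethyl-2-methylidenedecahydronaphthalen-1-yl]butanoate
Conditions: Dess–Martin periodinane, NaHCO3, CH2Cl2, 0 °C
Reagents that add atoms: none
Why: Neutral Dess–Martin oxidation converges both carbinol epimers on the C11 ketone without moving the C13 methylidene into conjugation.

**Step 18**
Reactants: 31
Product: 32 prop-2-enyl (4R)-4-hydroxy-2-methylidene-4-[(1S,4aS,8aS)-5,5,8a-trimethyl-2-methylidenedecahydronaphthalen-1-yl]butanoate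
Conditions: (S)-2-methyl-CBS-oxazaborolidine, catecholborane, toluene, −78 °C
Reagents that add atoms: none
Why: CBS reduction, with the decalin as the large and the CH2 as the small ketone substituent, should give the 11R alcohol; Felkin–Anh hydride delivery anti to C10 points the same way, and catecholborane spares the acrylate and the alkenes.

**Step 19**
Reactants: 32
Product: 33 prop-2-enyl (4R)-4-acetoxy-2-methylidene-4-[(1S,4aS,8aS)-5,5,8a-trimethyl-2-methylidenedecahydronaphthalen-1-yl]butanoate
Conditions: Ac2O, pyridine, DMAP (cat.), CH2Cl2, 0 °C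
Reagents that add atoms: acetic anhydride, CC(=O)OC(C)=O
Why: Acylation caps the C11 hydroxyl before it can lactonize onto the ester.

**Step 20**
Reactants: 33
Product: 34 (1R)-2-(2-oxo-2,5-dihydrofuran-3-yl)-1-[(1S,4aS,8aS)-5,5,8a-trimethyl-2-methylidenedecahydronaphthalen-1-yl]ethyl acetate (target)
Conditions: second-generation Grubbs catalyst (5 mol%), CH2Cl2, 40 °C
Reagents that add atoms: none
Why: Ring-closing metathesis of the allyl 2-substituted acrylate closes the α-substituted butenolide (five-membered ring, C13=C14) with loss of ethene; the hindered C8 methylidene would have to form a tetrasubstituted cyclopentene and should stay out.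

**Compound list**
1 | iodomethyl 2,2-dimethylpropanoate | CC(C)(C)C(=O)OCI | starting material
2 | diethylzinc | CC[Zn]CC | starting material
3 | bis[(pivaloyloxy)methyl]zinc | CC(C)(C)C(=O)OC[Zn]COC(=O)C(C)(C)C | intermediate
4 | 4,4-dimethoxycyclohexa-2,5-dien-1-one | COC1(OC)C=CC(=O)C=C1 | starting material
5 | zinc enolate of 6, formed in the flask | COC1(OC)C=CC(O[Zn]COC(=O)C(C)(C)C)=C[C@H]1COC(=O)C(C)(C)C | intermediate
6 | [(1S)-2,2-dimethoxy-5-oxocyclohex-3-en-1-yl]methyl pivalate | COC1(OC)C=CC(=O)C[C@H]1COC(=O)C(C)(C)C | intermediate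
7 | lithium enolate of 6, formed in the flask | COC1(OC)C=CC(O[Li])=C[C@H]1COC(=O)C(C)(C)C | intermediate
8 | [(1S,6R)-2,2-dimethoxy-6-methyl-5-oxocyclohex-3-en-1-yl]methyl pivalate | COC1(OC)C=CC(=O)[C@H](C)[C@H]1COC(=O)C(C)(C)C | intermediate
9 | lithium enolate of 8, formed in the flask | COC1(OC)C=CC(O[Li])=C(C)[C@H]1COC(=O)C(C)(C)C | intermediate
10 | [(1S,6R)-2,2-dimethoxy-6-methyl-5-oxo-6-[(4,4,5,5-tetramethyl-1,3,2-dioxaborolan-2-yl)methyl]cyclohex-3-en-1-yl]methyl pivalate | COC1(OC)C=CC(=O)[C@](C)(CB2OC(C)(C)C(C)(C)O2)[C@H]1COC(=O)C(C)(C)C | intermediate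
11 | {[(1R,6S)-5,5-dimethoxy-1-methyl-2-oxo-6-[(pivaloyloxy)methyl]cyclohex-3-en-1-yl]methyl}boronic acid | COC1(OC)C=CC(=O)[C@](C)(CB(O)O)[C@H]1COC(=O)C(C)(C)C | intermediate
12 | 3-methylbut-2-enal | CC(C)=CC=O | starting material
13 | 4-methylbenzenesulfonohydrazide | Cc1ccc(cc1)S(=O)(=O)NN | starting material
14 | N'-[(1E)-3-methylbut-2-en-1-ylidene]-4-methylbenzenesulfonohydrazide | CC(C)=C/C=N/NS(=O)(=O)c1ccc(C)cc1 | intermediate
15 | 1-diazo-3-methylbut-2-ene, formed in the flask | CC(C)=CC=[N+]=[N-] | intermediate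
16 | [1-[(1R,6S)-5,5-dimethoxy-1-methyl-2-oxo-6-[(pivaloyloxy)methyl]cyclohex-3-en-1-yl]-4-methylpent-3-en-2-yl]boronic acid (both epimers at the boron-bearing carbon), formed in the flask | COC1(OC)C=CC(=O)[C@](C)(CC(B(O)O)C=C(C)C)[C@H]1COC(=O)C(C)(C)C | intermediate
17 | dihydroxyboryl ether (borate ester) of 18, formed in the flask | COC1(OC)C=CC2(OB(O)O)C(C)(C)C=CC[C@]2(C)[C@H]1COC(=O)C(C)(C)C | intermediate
18 | [(1S,8aR)-4a-hydroxy-2,2-dimethoxy-5,5,8a-trimethyl-1,2,4a,5,8,8a-hexahydronaphthalen-1-yl]methyl pivalate (C4a not controlled) | COC1(OC)C=CC2(O)C(C)(C)C=CC[C@]2(C)[C@H]1COC(=O)C(C)(C)C | intermediate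
19 | [(1S,8aR)-4a-hydroxy-2,2-dimethoxy-5,5,8a-trimethyldecahydronaphthalen-1-yl]methyl pivalate (C4a not controlled) | COC1(OC)CCC2(O)C(C)(C)CCC[C@]2(C)[C@H]1COC(=O)C(C)(C)C | intermediate
20 | [(1S,8aR)-2,2-dimethoxy-5,5,8a-trimethyl-1,2,3,5,6,7,8,8a-octahydronaphthalen-1-yl]methyl pivalate | COC1(OC)CC=C2C(C)(C)CCC[C@]2(C)[C@H]1COC(=O)C(C)(C)C | intermediate
21 | [(1S,4aS,8aS)-2,2-dimethoxy-5,5,8a-trimethyldecahydronaphthalen-1-yl]methyl pivalate | COC1(OC)CC[C@H]2C(C)(C)CCC[C@]2(C)[C@H]1COC(=O)C(C)(C)C | intermediate
22 | [(1S,4aS,8aS)-5,5,8a-trimethyl-2-oxodecahydronaphthalen-1-yl]methyl pivalate | O=C1CC[C@H]2C(C)(C)CCC[C@]2(C)[C@H]1COC(=O)C(C)(C)C | intermediate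
23 | [(1S,4aS,8aS)-5,5,8a-trimethyl-2-methylidenedecahydronaphthalen-1-yl]methyl pivalate | C=C1CC[C@H]2C(C)(C)CCC[C@]2(C)[C@H]1COC(=O)C(C)(C)C | intermediate
24 | [(1S,4aS,8aS)-5,5,8a-trimethyl-2-methylidenedecahydronaphthalen-1-yl]methanol (albicanol) | C=C1CC[C@H]2C(C)(C)CCC[C@]2(C)[C@H]1CO | intermediate
25 | (1S,4aS,8aS)-5,5,8a-trimethyl-2-methylidenedecahydronaphthalene-1-carbaldehyde (albicanal) | C=C1CC[C@H]2C(C)(C)CCC[C@]2(C)[C@H]1C=O | intermediate
26 | 2-(bromomethyl)prop-2-enoic acid | C=C(CBr)C(=O)O | starting material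
27 | prop-2-en-1-ol | C=CCO | starting material
28 | prop-2-en-1-yl 2-(bromomethyl)prop-2-enoate | C=CCOC(=O)C(=C)CBr | intermediate
29 | [2-(prop-2-enyloxycarbonyl)prop-2-enyl]zinc bromide, formed in the flask | C=CCOC(=O)C(=C)C[Zn]Br | intermediate
30 | prop-2-enyl 4-hydroxy-2-methylidene-4-[(1S,4aS,8aS)-5,5,8a-trimethyl-2-methylidenedecahydronaphthalen-1-yl]butanoate (both C4 epimers) | C=C1CC[C@H]2C(C)(C)CCC[C@]2(C)[C@H]1C(O)CC(=C)C(=O)OCC=C | intermediate
31 | prop-2-enyl 2-methylidene-4-oxo-4-[(1S,4aS,8aS)-5,5,8a-trimethyl-2-methylidenedecahydronaphthalen-1-yl]butanoate | C=C1CC[C@H]2C(C)(C)CCC[C@]2(C)[C@H]1C(=O)CC(=C)C(=O)OCC=C | intermediate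
32 | prop-2-enyl (4R)-4-hydroxy-2-methylidene-4-[(1S,4aS,8aS)-5,5,8a-trimethyl-2-methylidenedecahydronaphthalen-1-yl]butanoate | C=C1CC[C@H]2C(C)(C)CCC[C@]2(C)[C@H]1[C@@H](CC(=C)C(=O)OCC=C)O | intermediate
33 | prop-2-enyl (4R)-4-acetoxy-2-methylidene-4-[(1S,4aS,8aS)-5,5,8a-trimethyl-2-methylidenedecahydronaphthalen-1-yl]butanoate | C=C1CC[C@H]2C(C)(C)CCC[C@]2(C)[C@H]1[C@@H](CC(=C)C(=O)OCC=C)OC(C)=O | intermediate
34 | (1R)-2-(2-oxo-2,5-dihydrofuran-3-yl)-1-[(1S,4aS,8aS)-5,5,8a-trimethyl-2-methylidenedecahydronaphthalen-1-yl]ethyl acetate | C=C1CC[C@H]2C(C)(C)CCC[C@]2(C)[C@H]1[C@@H](CC1=CCOC1=O)OC(C)=O | target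

**Step count**
Total: 20 steps. Longest linear sequence: 18 steps (steps 1–5, 7–14 and 16–20).

**Steps most likely to fail**

Step 7. The bridged, boat-like transition state for allyl transfer onto C5 may be too slow, so that protodeboronation of 16 with double-bond shift, or cyclization of the diazoalkane to a pyrazole, takes over. The fallback sets out from 8 and comes back at 21, building ring A by classical annulation. Hydrogenation of 8 (H2, Pd/C) should give the saturated methyl ketone F1. Robinson annulation of F1 with ethyl vinyl ketone (t-BuOK cat., t-BuOH; then NaOMe, MeOH) should add at the more substituted α-carbon anti to the C9 arm and condense to the bicyclic enone F2. Reductive methylation (Li, NH3, THF, 1 equiv t-BuOH; then MeI) should give the trans-fused 4,4-dimethyl ketone F3. Wolff–Kishner reduction (N2H4·H2O, KOH, diethylene glycol, 200 °C) removes the C3 carbonyl and, with loss of the pivalate, gives the alcohol F4. Pivaloylation of F4 (PivCl, pyridine) returns 21.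

Step 2. The chelated α-acyloxyalkylzinc may transfer its group to copper too slowly, or the catalyst may discriminate the two enone faces poorly. The fallback sets out from 4 and comes back at 6. Rhodium-catalysed asymmetric conjugate addition ([Rh(OH)(cod)]2, BINAP, potassium vinyltrifluoroborate, dioxane/H2O) should give the vinyl enone F5. Chemoselective ozonolysis of the electron-rich vinyl group (O3, CH2Cl2/MeOH, −78 °C; Me2S) gives the aldehyde F6, which is reduced at once to limit epimerization at C9. Aldehyde-selective reduction (NaBH(OAc)3) gives the alcohol F7, and pivaloylation (PivCl, pyridine) returns 6.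

Step 10. The alkene between two quaternary carbons may accept the hydrogen atom sluggishly, or the C5 radical may be quenched with poor facial selectivity. The fallback sets out from 20 and comes back at 22. Acetal hydrolysis (PPTS, acetone/H2O) gives the β,γ-unsaturated ketone F8. Isomerization into conjugation under acid (p-TsOH, benzene, rt), chosen over base so that the β-pivaloyloxy ketone does not eliminate, protonates C5 under thermodynamic control and should give the trans-fused enone F9. Hydrogenation (H2, Pd/C) then gives 22.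

**Further compounds**
F1 | step 7 | [(1S,2R)-6,6-dimethoxy-2-methyl-3-oxocyclohexyl]methyl pivalate | COC1(OC)CCC(=O)[C@H](C)[C@H]1COC(=O)C(C)(C)C
F2 | step 7 | [(1S,8aR)-2,2-dimethoxy-5,8a-dimethyl-6-oxo-1,2,3,4,6,7,8,8a-octahydronaphthalen-1-yl]methyl pivalate | COC1(OC)CCC2=C(C)C(=O)CC[C@]2(C)[C@H]1COC(=O)C(C)(C)C
F3 | step 7 | [(1S,4aR,8aS)-2,2-dimethoxy-5,5,8a-trimethyl-6-oxodecahydronaphthalen-1-yl]methyl pivalate | COC1(OC)CC[C@H]2C(C)(C)C(=O)CC[C@]2(C)[C@H]1COC(=O)C(C)(C)C
F4 | step 7 | [(1S,4aS,8aS)-2,2-dimethoxy-5,5,8a-trimethyldecahydronaphthalen-1-yl]methanol | COC1(OC)CC[C@H]2C(C)(C)CCC[C@]2(C)[C@H]1CO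
F5 | step 2 | (5S)-5-ethenyl-4,4-dimethoxycyclohex-2-en-1-one | COC1(OC)C=CC(=O)C[C@H]1C=C
F6 | step 2 | (1S)-2,2-dimethoxy-5-oxocyclohex-3-ene-1-carbaldehyde | COC1(OC)C=CC(=O)C[C@H]1C=O
F7 | step 2 | (5S)-5-(hydroxymethyl)-4,4-dimethoxycyclohex-2-en-1-one | COC1(OC)C=CC(=O)C[C@H]1CO
F8 | step 10 | [(1S,8aR)-5,5,8a-trimethyl-2-oxo-1,2,3,5,6,7,8,8a-octahydronaphthalen-1-yl]methyl pivalate | O=C1CC=C2C(C)(C)CCC[C@]2(C)[C@H]1COC(=O)C(C)(C)C
F9 | step 10 | [(1S,4aS,8aS)-5,5,8a-trimethyl-2-oxo-1,2,4a,5,6,7,8,8a-octahydronaphthalen-1-yl]methyl pivalate | O=C1C=C[C@H]2C(C)(C)CCC[C@]2(C)[C@H]1COC(=O)C(C)(C)C
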